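**Retrosynthetic overview**

1. Each ring is numbered from its carboxyl carbon C1. Ring A has the biaryl bond at C2 and OH on C3 to C5. Ring B has the biaryl bond at C2, OH on C3 and C4, and the ether O on C5. Ring C has the ether O on C2 and OH on C3 to C5. The plan rests on one feature: rings B and C are two copies of one gallate joined from O5 of ring B to C2 of ring C. Ring A is a third gallate on C2 of ring B, so all 21 carbons come from methyl gallate.
2. Last disconnection: neutral hydrogenolysis of a precursor that carries only benzyl groups and one diphenylmethylene ketal. Acidic deprotection would close the ellagic-type lactones of the open triacid.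
3. The C2(A)–C2(B) bond comes from an intramolecular Pd-catalysed arylation of an ester that ties the ring A carboxyl to O3 of ring B. The six-membered lactone formed is later opened by saponification and trapped by benzylation.
4. The O5(B)–C2(C) ether comes from oxidative dimerisation of methyl 3-O-allylgallate. The sequence is ortho-quinone formation, hetero-Diels–Alder addition (O5–C2 and O4–C3 bonds) and reductive release of O4–C3. Allyl is used on O3 because it must later be removed beside benzyl ethers.
5. Ring order: the three arenes are bought. The protecting dioxole forms in step 1. The 1,4-dioxane forms and opens in step 4. The lactone forms in step 12 and opens in step 13.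

Key step: step 4

Assumption: the target string fixes no configuration at the hindered A–B axis, so the axis is made racemic; the free triacid lactonises in acid or on heating, so it is released last under neutral conditions and kept cold.

**Step 1**
Reactants: 1 methyl gallate
Product: 2 methyl 7-hydroxy-2,2-diphenyl-1,3-benzodioxole-5-carboxylate (4,5-O-diphenylmethylene ketal of methyl gallate, O3–H free)
Conditions: Ph2CCl2 (1.3 equiv), neat, 170 °C
Reagents that add atoms: dichlorodiphenylmethane, ClC(Cl)(c1ccccc1)c1ccccc1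
Why: Catechol ketalisation with a gem-dichloride; only two neighbouring hydroxyls can bridge one carbon and the two such pairs of the gallate are equivalent by symmetry, so one dioxole and one free outer phenol should result.

**Step 2**
Reactants: 2 methyl 7-hydroxy-2,2-diphenyl-1,3-benzodioxole-5-carboxylate
Product: 3 methyl 7-(allyloxy)-2,2-diphenyl-1,3-benzodioxole-5-carboxylate
Conditions: allyl bromide, K2CO3, acetone, reflux
Reagents that add atoms: allyl bromide, C=CCBr
Why: Williamson ether synthesis on the only free phenol, placing an alkyl-type donor on O3 that is orthogonal to the benzyl ethers used later.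

**Step 3**
Reactants: 3 methyl 7-(allyloxy)-2,2-diphenyl-1,3-benzodioxole-5-carboxylate
Product: 4 methyl 3-(allyloxy)-4,5-dihydroxybenzoate
Conditions: AcOH/H2O 4:1, reflux
Reagents that add atoms: none
Why: Acid hydrolysis of the ketal through its diphenyl-stabilised oxocarbenium ion; the methyl ester and allyl ether are inert and the temperature is far below that of a Claisen rearrangement.

**Step 4**
Reactants: 4 methyl 3-(allyloxy)-4,5-dihydroxybenzoate (two molecules)
Product: 7 methyl 3-(allyloxy)-2-[3-(allyloxy)-2-hydroxy-5-(methoxycarbonyl)phenoxy]-4,5-dihydroxybenzoate, via ortho-quinone 5 (not isolated), via cis-fused dioxane adduct 6 (not isolated)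
Conditions: o-chloranil (1.0 equiv per 4), Et2O, −40 °C; B(OAc)3 (1 equiv), CH2Cl2, −40 °C → rt; Na2S2O4, THF/H2O, rt, Ar
Reagents that add atoms: none
Why: o-Chloranil dehydrogenates each catechol 4 to quinone 5, and two molecules of 5 combine in an inverse-electron-demand hetero-Diels–Alder reaction in which the Lewis-acid-bound O=C4–C5=O unit of one (future ring B) is the 4π partner and the allyloxy enol-ether bond C2=C3 of the other (future ring C) is the 2π partner. Bond formation is strongly asynchronous: nucleophilic C2 bonds to O5 because the charge then lands on O4, para to the ester of a ring that has just become aromatic, and O4 closes onto the oxocarbenium carbon C3, so the one new ring, the 1,4-dioxane of 6, is closed by [4+2] cycloaddition (6-exo-trig capture in the stepwise limit). The closest known reaction type is the addition of ortho-quinones to enol ethers to give 2,3-dihydro-1,4-benzodioxines, and the dimerisation of gallate-derived ortho-quinones is itself known. The two stereocentres of 6 (C2 and C3 of ring C) are set cis by suprafacial addition, are racemic, and both vanish on aromatisation. Na2S2O4 reduces the remaining C4,C5-dione of ring C to its ene-diol, which expels the O4 phenoxide of ring B (a far better leaving group than allyloxide) from ketal carbon C3, and tautomerisation of C2–H restores the arene with only the O5–C2 ether left. The step needs hetero- over carbo-Diels–Alder periselectivity, C2=C3 over C6=C1 site selectivity and O5-to-C2 orientation, which rest on the donor allyloxy group on C3 (C6=C1 is acceptor-substituted), on the ester para to O4 and on B(OAc)3 activating the dione.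

**Step 5**
Reactants: 7 methyl 3-(allyloxy)-2-[3-(allyloxy)-2-hydroxy-5-(methoxycarbonyl)phenoxy]-4,5-dihydroxybenzoate
Product: 8 methyl 3-(allyloxy)-2-[3-(allyloxy)-2-(benzyloxy)-5-(methoxycarbonyl)phenoxy]-4,5-bis(benzyloxy)benzoate
Conditions: BnBr (3.6 equiv), K2CO3, DMF, rt, Ar
Reagents that add atoms: benzyl bromide, BrCc1ccccc1
Why: Threefold Williamson etherification of O4 of ring B and O4 and O5 of ring C, run under argon so that the catechol is not re-oxidised.

**Step 6**
Reactants: 8 methyl 3-(allyloxy)-2-[3-(allyloxy)-2-(benzyloxy)-5-(methoxycarbonyl)phenoxy]-4,5-bis(benzyloxy)benzoate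
Product: 9 methyl 4,5-bis(benzyloxy)-2-[2-(benzyloxy)-3-hydroxy-5-(methoxycarbonyl)phenoxy]-3-hydroxybenzoate (O3–H free on rings B and C)
Conditions: Pd(PPh3)4 (5 mol %), morpholine, THF, rt
Reagents that add atoms: none
Why: Tsuji–Trost deallylation; zerovalent palladium ionises both aryl allyl ethers to π-allyl complexes that morpholine captures, while benzyl ethers and methyl esters are untouched.

**Step 7**
Reactants: 2 methyl 7-hydroxy-2,2-diphenyl-1,3-benzodioxole-5-carboxylate
Product: 10 methyl 7-(benzyloxy)-2,2-diphenyl-1,3-benzodioxole-5-carboxylate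
Conditions: BnBr, K2CO3, acetone, reflux
Reagents that add atoms: benzyl bromide, BrCc1ccccc1
Why: Williamson ether synthesis on the single phenol, starting the ring A fragment from the intermediate already made in step 1.

**Step 8**
Reactants: 10 methyl 7-(benzyloxy)-2,2-diphenyl-1,3-benzodioxole-5-carboxylate
Product: 11 methyl 7-(benzyloxy)-4-bromo-2,2-diphenyl-1,3-benzodioxole-5-carboxylate (gallate numbering: Br on C2, ketal on O3 and O4, OBn on C5)
Conditions: NBS (1.05 equiv), MeCN, 0 °C → rt, dark
Reagents that add atoms: N-bromosuccinimide, O=C1CCC(=O)N1Br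
Why: Electrophilic aromatic bromination; the position para to the benzyloxy group and ortho to the tied-back dioxole oxygen is the less shielded one, and this is the orientation known for 7-alkoxy-1,3-benzodioxole-5-carboxylates.

**Step 9**
Reactants: 11 methyl 7-(benzyloxy)-4-bromo-2,2-diphenyl-1,3-benzodioxole-5-carboxylate
Product: 12 7-(benzyloxy)-4-bromo-2,2-diphenyl-1,3-benzodioxole-5-carboxylic acid
Conditions: LiOH, THF/MeOH/H2O, 50 °C; then 1 M HCl, 0 °C
Reagents that add atoms: lithium hydroxide, [Li+].[OH-]
Why: Ester saponification; the ketal, benzyl ether and aryl bromide are stable to base, and the brief cold acidification does not touch the ketal.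

**Step 10**
Reactants: 9 methyl 4,5-bis(benzyloxy)-2-[2-(benzyloxy)-3-hydroxy-5-(methoxycarbonyl)phenoxy]-3-hydroxybenzoate; 12 7-(benzyloxy)-4-bromo-2,2-diphenyl-1,3-benzodioxole-5-carboxylic acid
Product: 13 monoester of 9 carrying the acyl group of 12 on O3 of ring B (O3–H of ring C still free)
Conditions: 12 (1.0 equiv, slow addition), DCC, DMAP (cat.), CH2Cl2, −10 °C → rt
Reagents that add atoms: none
Why: Steglich esterification under kinetic control; O3–H of ring B has a C–H neighbour whereas O3–H of ring C sits between the aryloxy group on C2 and the benzyloxy group on C4, so one equivalent of the bulky ortho-bromo acyl donor should take the open phenol.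

**Step 11**
Reactants: 13 ring B O3 monoester
Product: 14 ring C O3 benzyl ether of 13
Conditions: BnBr, K2CO3, DMF, rt
Reagents that add atoms: benzyl bromide, BrCc1ccccc1
Why: Williamson etherification of the remaining hindered phenol under anhydrous mild base, which removes a phenoxide that could scramble the aryl ester in the hot arylation step.

**Step 12**
Reactants: 14 aryl 2-bromobenzoate
Product: 15 benzo[c]chromen-6-one lactone (C2 of ring A bonded to C2 of ring B; ring A carbonyl on O3 of ring B)
Conditions: Pd(OAc)2 (10 mol %), PPh3 (20 mol %), NaOAc, DMA, 125 °C, Ar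
Reagents that add atoms: none
Why: Intramolecular Pd-catalysed direct arylation of an aryl 2-halobenzoate (biaryl lactone method), in which zerovalent palladium inserts into C–Br, acetate-assisted metalation–deprotonation occurs at C2–H of ring B (the only free position ortho to the ester oxygen and the most acidic C–H), reductive elimination closes the six-membered lactone, and the tied-back ketal beside the bromide offers no C–H for the competing cyclisation that an O-benzyl group there would allow.

**Step 13**
Reactants: 15 benzo[c]chromen-6-one lactone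
Product: 17 tribenzyl ester of hexa-O-benzyl-3,4-O-diphenylmethylene (ring A) valoneaic acid, via tetrapotassium salt 16 (not isolated)
Conditions: KOH (6 equiv), dioxane/H2O, 90 °C, Ar; evaporate; BnBr (10 equiv), Bu4NI (cat.), DMF, 50 °C
Reagents that add atoms: potassium hydroxide, [K+].[OH-]; benzyl bromide, BrCc1ccccc1
Why: Saponification followed by O-alkylation (the alkylative opening of biaryl lactones used to turn ellagic acid into hexa-O-alkyldiphenates); hydroxide cleaves both methyl esters and the lactone, and because the salt is never acidified the O3 phenoxide of ring B is capped before it can close back onto the ring A carboxyl.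

**Step 14**
Reactants: 17 tribenzyl ester of hexa-O-benzyl-3,4-O-diphenylmethylene (ring A) valoneaic acid
Product: 18 valoneaic acid
Conditions: H2 (1 atm), 10% Pd/C, THF/MeOH, rt; filter, concentrate below 25 °C, lyophilise
Reagents that add atoms: none
Why: Catalytic hydrogenolysis cleaves the nine benzylic C–O bonds and the doubly benzylic ketal under neutral conditions, which should leave the three carboxyl groups open rather than lactonised, and no stereocentre is involved.

**Compound list**

1 | methyl gallate | COC(=O)c1cc(O)c(O)c(O)c1 | starting material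
2 | methyl 7-hydroxy-2,2-diphenyl-1,3-benzodioxole-5-carboxylate | COC(=O)c1cc(O)c2OC(c3ccccc3)(c3ccccc3)Oc2c1 | intermediate
3 | methyl 7-(allyloxy)-2,2-diphenyl-1,3-benzodioxole-5-carboxylate | COC(=O)c1cc(OCC=C)c2OC(c3ccccc3)(c3ccccc3)Oc2c1 | intermediate
4 | methyl 3-(allyloxy)-4,5-dihydroxybenzoate | COC(=O)c1cc(O)c(O)c(OCC=C)c1 | intermediate
5 | methyl 5-(allyloxy)-3,4-dioxocyclohexa-1,5-diene-1-carboxylate (4,5-quinone of 4) | COC(=O)C1=CC(=O)C(=O)C(OCC=C)=C1 | intermediate
6 | hetero-Diels–Alder dimer of 5: O5 of ring B on C2 and O4 of ring B on C3 of ring C, cis-fused 1,4-dioxane, racemic (one enantiomer drawn) | COC(=O)c1cc(OCC=C)c2O[C@]3(OCC=C)C(=O)C(=O)C=C(C(=O)OC)[C@@H]3Oc2c1 | intermediate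
7 | methyl 3-(allyloxy)-2-[3-(allyloxy)-2-hydroxy-5-(methoxycarbonyl)phenoxy]-4,5-dihydroxybenzoate | COC(=O)c1cc(OCC=C)c(O)c(Oc2c(C(=O)OC)cc(O)c(O)c2OCC=C)c1 | intermediate
8 | methyl 3-(allyloxy)-2-[3-(allyloxy)-2-(benzyloxy)-5-(methoxycarbonyl)phenoxy]-4,5-bis(benzyloxy)benzoate | COC(=O)c1cc(OCC=C)c(OCc2ccccc2)c(Oc2c(C(=O)OC)cc(OCc3ccccc3)c(OCc3ccccc3)c2OCC=C)c1 | intermediate
9 | methyl 4,5-bis(benzyloxy)-2-[2-(benzyloxy)-3-hydroxy-5-(methoxycarbonyl)phenoxy]-3-hydroxybenzoate | COC(=O)c1cc(O)c(OCc2ccccc2)c(Oc2c(C(=O)OC)cc(OCc3ccccc3)c(OCc3ccccc3)c2O)c1 | intermediate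
10 | methyl 7-(benzyloxy)-2,2-diphenyl-1,3-benzodioxole-5-carboxylate | COC(=O)c1cc(OCc2ccccc2)c2OC(c3ccccc3)(c3ccccc3)Oc2c1 | intermediate
11 | methyl 7-(benzyloxy)-4-bromo-2,2-diphenyl-1,3-benzodioxole-5-carboxylate | COC(=O)c1cc(OCc2ccccc2)c2OC(c3ccccc3)(c3ccccc3)Oc2c1Br | intermediate
12 | 7-(benzyloxy)-4-bromo-2,2-diphenyl-1,3-benzodioxole-5-carboxylic acid | OC(=O)c1cc(OCc2ccccc2)c2OC(c3ccccc3)(c3ccccc3)Oc2c1Br | intermediate
13 | ester of 12 with O3 of ring B of 9, O3–H of ring C free | COC(=O)c1cc(OC(=O)c2cc(OCc3ccccc3)c3OC(c4ccccc4)(c4ccccc4)Oc3c2Br)c(OCc2ccccc2)c(Oc2c(C(=O)OC)cc(OCc3ccccc3)c(OCc3ccccc3)c2O)c1 | intermediate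
14 | ring C O3 benzyl ether of 13 | COC(=O)c1cc(OC(=O)c2cc(OCc3ccccc3)c3OC(c4ccccc4)(c4ccccc4)Oc3c2Br)c(OCc2ccccc2)c(Oc2c(C(=O)OC)cc(OCc3ccccc3)c(OCc3ccccc3)c2OCc3ccccc3)c1 | intermediate
15 | benzo[c]chromen-6-one lactone with the A–B biaryl bond (racemic, twisted) | COC(=O)c1cc(Oc2c(C(=O)OC)cc(OCc3ccccc3)c(OCc3ccccc3)c2OCc3ccccc3)c(OCc2ccccc2)c2OC(=O)c3cc(OCc4ccccc4)c4OC(c5ccccc5)(c5ccccc5)Oc4c3-c12 | intermediate
16 | tetrapotassium salt: three carboxylates and the O3 phenoxide of ring B | [K+].[K+].[K+].[K+].[O-]C(=O)c1cc(Oc2c(C(=O)[O-])cc(OCc3ccccc3)c(OCc3ccccc3)c2OCc3ccccc3)c(OCc2ccccc2)c([O-])c1-c1c(C(=O)[O-])cc(OCc2ccccc2)c2OC(c3ccccc3)(c3ccccc3)Oc12 | intermediate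
17 | tribenzyl ester; benzyl ethers on O5 of ring A, O3 and O4 of ring B, O3 to O5 of ring C; diphenylmethylene ketal on O3 and O4 of ring A (racemic axis) | O=C(OCc1ccccc1)c1cc(Oc2c(C(=O)OCc3ccccc3)cc(OCc3ccccc3)c(OCc3ccccc3)c2OCc3ccccc3)c(OCc2ccccc2)c(OCc2ccccc2)c1-c1c(C(=O)OCc2ccccc2)cc(OCc2ccccc2)c2OC(c3ccccc3)(c3ccccc3)Oc12 | intermediate
18 | valoneaic acid | O=C(O)c1cc(O)c(O)c(O)c1Oc1cc(C(=O)O)c(-c2c(C(=O)O)cc(O)c(O)c2O)c(O)c1O | target

**Step count**

- Total step count: 14.
- Longest linear sequence: 11 steps (1, 2, 3, 4, 5, 6, 10, 11, 12, 13, 14).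
- The ring A branch (steps 7 to 9) leaves from compound 2.

**Steps most likely to fail**

**Step 4.** The quinone may dimerise through its carbon diene (carbocyclic Diels–Alder addition), the hetero-addition may take the opposite orientation, or the quinone may polymerise before it dimerises.

The fallback sets out from 4 and 1 and comes back at 14. It makes the ether by Ullmann condensation instead of oxidation.
- Catechol 4 is benzylated once (BnBr, one equivalent of KHCO3, DMF) on the more acidic O4–H para to the ester. This gives methyl 3-(allyloxy)-4-(benzyloxy)-5-hydroxybenzoate F1.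
- Methyl gallate 1 is perbenzylated (BnBr, K2CO3) to methyl 3,4,5-tris(benzyloxy)benzoate F2.
- F2 is brominated with NBS to methyl 2-bromo-3,4,5-tris(benzyloxy)benzoate F3.
- CuBr, N,N-dimethylglycine and Cs2CO3 in dioxane at 100 °C should join the phenol of F1 to the ester-activated C2–Br of F3. This gives methyl 2-[3-(allyloxy)-2-(benzyloxy)-5-(methoxycarbonyl)phenoxy]-3,4,5-tris(benzyloxy)benzoate F4.
- Pd(PPh3)4 and morpholine remove the single allyl group. This gives methyl 3,4,5-tris(benzyloxy)-2-[2-(benzyloxy)-3-hydroxy-5-(methoxycarbonyl)phenoxy]benzoate F5.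
- DCC/DMAP esterification of F5 with 12 gives 14.

**Step 12.** Metalation at the crowded C2–H of ring B may be slower than hydrodebromination of the aryl–palladium intermediate, or slower than thermal cleavage of the aryl ester.

The fallback sets out from 14 and comes back at 15. It replaces C–H arylation by a tethered Ullmann coupling of two C–Br bonds.
- K2CO3 in MeOH/THF cleaves the aryl ester of 14. This returns methyl 3,4,5-tris(benzyloxy)-2-[2-(benzyloxy)-3-hydroxy-5-(methoxycarbonyl)phenoxy]benzoate F5 and bromo ester 11, which is saponified again as in step 9.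
- Br2 with NaOAc in AcOH should brominate F5 beside the free phenol at C2 of ring B, the orientation typical of 3-hydroxy-4-alkoxybenzoyl compounds. This gives methyl 3,4,5-tris(benzyloxy)-2-[2-(benzyloxy)-4-bromo-3-hydroxy-5-(methoxycarbonyl)phenoxy]benzoate F6.
- DCC/DMAP esterification with 12 gives the ester-tethered dibromide F7.
- Activated Cu powder in DMF at 120 °C couples the two carbonyl-activated C–Br bonds of F7 to give lactone 15.

**Step 10.** The two phenols may not be told apart well enough, so that the hindered phenol is acylated too or diacylation occurs.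

The fallback sets out from 9 and comes back at 14. It replaces direct acylation by a protecting-group relay in which a wrong silylation can be reversed and the material recycled.
- TIPSCl and imidazole in DMF at 0 °C silylate the open O3–H of ring B to give the ring B O3 triisopropylsilyl ether F8.
- BnBr and K2CO3 in acetone cap the hindered ring C phenol to give the silyl benzyl ether F9.
- Bu4NF in THF frees methyl 3,4,5-tris(benzyloxy)-2-[2-(benzyloxy)-3-hydroxy-5-(methoxycarbonyl)phenoxy]benzoate F5.
- DCC/DMAP esterification of F5 with 12 gives 14.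

**Further compounds**

F1 | step 4 | methyl 3-(allyloxy)-4-(benzyloxy)-5-hydroxybenzoate | COC(=O)c1cc(O)c(OCc2ccccc2)c(OCC=C)c1
F2 | step 4 | methyl 3,4,5-tris(benzyloxy)benzoate | COC(=O)c1cc(OCc2ccccc2)c(OCc2ccccc2)c(OCc2ccccc2)c1
F3 | step 4 | methyl 2-bromo-3,4,5-tris(benzyloxy)benzoate | COC(=O)c1cc(OCc2ccccc2)c(OCc2ccccc2)c(OCc2ccccc2)c1Br
F4 | step 4 | methyl 2-[3-(allyloxy)-2-(benzyloxy)-5-(methoxycarbonyl)phenoxy]-3,4,5-tris(benzyloxy)benzoate | COC(=O)c1cc(OCC=C)c(OCc2ccccc2)c(Oc2c(C(=O)OC)cc(OCc3ccccc3)c(OCc3ccccc3)c2OCc3ccccc3)c1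
F5 | step 4 | methyl 3,4,5-tris(benzyloxy)-2-[2-(benzyloxy)-3-hydroxy-5-(methoxycarbonyl)phenoxy]benzoate | COC(=O)c1cc(O)c(OCc2ccccc2)c(Oc2c(C(=O)OC)cc(OCc3ccccc3)c(OCc3ccccc3)c2OCc3ccccc3)c1
F6 | step 12 | methyl 3,4,5-tris(benzyloxy)-2-[2-(benzyloxy)-4-bromo-3-hydroxy-5-(methoxycarbonyl)phenoxy]benzoate | COC(=O)c1cc(Oc2c(C(=O)OC)cc(OCc3ccccc3)c(OCc3ccccc3)c2OCc3ccccc3)c(OCc2ccccc2)c(O)c1Br
F7 | step 12 | ester-tethered dibromide (ester of 12 with O3 of ring B of F6) | COC(=O)c1cc(Oc2c(C(=O)OC)cc(OCc3ccccc3)c(OCc3ccccc3)c2OCc3ccccc3)c(OCc2ccccc2)c(OC(=O)c2cc(OCc3ccccc3)c3OC(c4ccccc4)(c4ccccc4)Oc3c2Br)c1Br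
F8 | step 10 | ring B O3 triisopropylsilyl ether of 9 | COC(=O)c1cc(O[Si](C(C)C)(C(C)C)C(C)C)c(OCc2ccccc2)c(Oc2c(C(=O)OC)cc(OCc3ccccc3)c(OCc3ccccc3)c2O)c1
F9 | step 10 | ring C O3 benzyl ether of F8 | COC(=O)c1cc(O[Si](C(C)C)(C(C)C)C(C)C)c(OCc2ccccc2)c(Oc2c(C(=O)OC)cc(OCc3ccccc3)c(OCc3ccccc3)c2OCc3ccccc3)c1
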